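## Retrosynthetic overview

1. End game: the α-methylene group is unmasked last from a dimethylamine adduct, the angelate is put on the free secondary C8–OH, and C9 is carried through ring closure as a carbinol that is oxidised afterwards.
2. Key disconnection C9–C10: the ten-membered carbocycle is closed by an intramolecular Nozaki–Hiyama–Kishi addition of a (Z)-alkenyl iodide (C10) to an aldehyde (C9) in a seco-aldehyde.
3. Enabling feature: the cis-fused γ-lactone ring (O–C6–C7–C11–C12) holds the C5 and C8 branches on one face; a temporary 2,2-dimethyl-1,3-dioxolane ring across O7/O8 (spiro at C7, absent from the target, cleaved afterwards) locks the C6–C7–C8–C9 torsion syn; the Z double bonds C4=C5 and C1=C10 bend the C5–C10 tether back, so C10 sits next to C9.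
4. The seco-aldehyde comes from a furanose by 1,2→2,3 acetonide migration and lactol-to-lactone transposition; C4=C5 from a dibromo-olefination, a trans-selective Negishi methylation and a B-alkyl Suzuki coupling; C1=C10 from one α-iodoethylidene Wittig olefination; C6, C7 and C8 from L-arabinose (3-ulose plus a masked acrylate enolate).
5. Ring order: furanose (chiral pool, temporary) → γ-lactone and dioxolane together → ten-membered ring → dioxolane removed.

Key step: step 13

Remark (assumption): the C11 centre made in step 4 and the C9 carbinol made in step 13 are carried as epimer mixtures because both become sp2 later (steps 18 and 14); their descriptors and the anomeric descriptor of lactols are left open in the SMILES, and atom numbers C1–C13 and O6–O9 refer to the target skeleton.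

## Route

Step 1
Reactants: 1 L-arabinose
Product: 2 5-O-(tert-butyldiphenylsilyl)-L-arabinofuranose
Conditions: TBDPSCl, imidazole, DMF, 0 °C to rt
Reagents that add atoms: tert-butyl(chloro)diphenylsilane, CC(C)(C)[Si](Cl)(c1ccccc1)c1ccccc1
Why: Selective silyl ether formation at the primary hydroxyl should trap the sugar as the furanose, because O5 can no longer close a pyranose; no stereocentre is touched.

Step 2
Reactants: 2 5-O-(tert-butyldiphenylsilyl)-L-arabinofuranose
Product: 3 5-O-TBDPS-1,2-O-isopropylidene-β-L-arabinofuranose
Conditions: Me2C(OMe)2, acetone, CSA (cat.), rt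
Reagents that add atoms: 2,2-dimethoxypropane, COC(C)(C)OC
Why: Acid-catalysed transacetalisation should engage the only cis-diol of the furanose (O1/O2 of the β-anomer) as a cis-fused dioxolane and leave the trans-disposed 3-OH free.

Step 3
Reactants: 3 5-O-TBDPS-1,2-O-isopropylidene-β-L-arabinofuranose
Product: 4 5-O-TBDPS-1,2-O-isopropylidene-β-L-threo-pentofuranos-3-ulose
Conditions: Dess–Martin periodinane, CH2Cl2, rt
Reagents that add atoms: none
Why: Dess–Martin oxidation of the lone secondary alcohol should give the 3-ulose under neutral conditions that do not epimerise C2 or C4.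

Step 4
Reactants: 4 5-O-TBDPS-1,2-O-isopropylidene-β-L-threo-pentofuranos-3-ulose; 5 methyl 3-(dimethylamino)propanoate
Product: 7 3-C-[2-(dimethylamino)-1-(methoxycarbonyl)ethyl]-5-O-TBDPS-1,2-O-isopropylidene-β-L-lyxofuranose, via lithium ester enolate 6 (not isolated)
Conditions: LiN(i-Pr)2, THF, −78 °C; then 4, −78 °C; AcOH quench
Reagents that add atoms: none
Why: Aldol-type 1,2-addition of the ester enolate (a masked acrylate anion) should occur on the convex face, anti to the 1,2-acetonide and to the C4 side chain, so the new tertiary carbinol (target C7) has its OH cis to O2 (L-lyxo); the centre next to the ester (target C11) is not controlled and is erased later.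

Step 5
Reactants: 7 3-C-[2-(dimethylamino)-1-(methoxycarbonyl)ethyl]-5-O-TBDPS-1,2-O-isopropylidene-β-L-lyxofuranose
Product: 8 3-C-[2-(dimethylamino)-1-(methoxycarbonyl)ethyl]-1,2-O-isopropylidene-β-L-lyxofuranose
Conditions: HF·pyridine, pyridine, THF, 0 °C to rt
Reagents that add atoms: none
Why: Fluoride-mediated desilylation under buffered, alkoxide-free conditions should free the primary alcohol without lactonisation onto the methyl ester or loss of the acetonide.

Step 6
Reactants: 8 3-C-[2-(dimethylamino)-1-(methoxycarbonyl)ethyl]-1,2-O-isopropylidene-β-L-lyxofuranose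
Product: 9 3-C-[2-(dimethylamino)-1-(methoxycarbonyl)ethyl]-1,2-O-isopropylidene-β-L-lyxo-pentodialdo-1,4-furanose
Conditions: Dess–Martin periodinane, CH2Cl2, 0 °C
Reagents that add atoms: none
Why: Dess–Martin oxidation should give the α-alkoxy aldehyde under non-basic conditions that preserve the C4 (target C6) configuration; the tertiary alcohol cannot be oxidised.

Step 7
Reactants: 9 3-C-[2-(dimethylamino)-1-(methoxycarbonyl)ethyl]-1,2-O-isopropylidene-β-L-lyxo-pentodialdo-1,4-furanose; 10 triphenylphosphine
Product: 12 furanose 2,2-dibromovinyl compound, via (dibromomethylene)triphenylphosphorane 11 (not isolated)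
Conditions: CBr4, PPh3, Et3N, CH2Cl2, 0 °C
Reagents that add atoms: carbon tetrabromide, BrC(Br)(Br)Br
Why: Ramirez dibromo-olefination (first stage of the Corey–Fuchs sequence): the ylide formed from PPh3 and CBr4 should condense with the aldehyde in a Wittig reaction under amine-buffered conditions that spare the α-alkoxy centre, the acetonide and the hindered tertiary alcohol; no stereocentre is formed.

Step 8
Reactants: 12 furanose 2,2-dibromovinyl compound
Product: 13 furanose (Z)-2-bromoprop-1-enyl compound
Conditions: MeZnCl (2.5 equiv), PdCl2(DPEphos) (cat.), THF, 0 °C to rt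
Reagents that add atoms: methylzinc chloride, C[Zn]Cl
Why: Palladium-catalysed trans-selective monoalkylation of a 1,1-dibromoalkene (Negishi coupling): oxidative addition should occur at the less hindered C–Br bond trans to the furanose carbon, so the methyl group enters trans and the remaining bromine stays cis to the ring carbon, which fixes the future C4=C5 geometry; the organozinc halide tolerates the ester, the acetonide and the amine.

Step 9
Reactants: 13 furanose (Z)-2-bromoprop-1-enyl compound; 14 acrolein diethyl acetal
Product: 16 furanose (Z)-5,5-diethoxy-2-methylpent-1-enyl compound, via B-(3,3-diethoxypropyl)-9-BBN 15 (not isolated)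
Conditions: 9-BBN, THF, 0 °C to rt; then 13, Pd(OAc)2 (cat.), SPhos (cat.), K3PO4, THF/H2O, 40 °C
Reagents that add atoms: none
Why: B-alkyl Suzuki–Miyaura coupling of the alkenyl bromide with the alkylborane proceeds with retention of alkene geometry, so C3 ends up cis to C6 (Z-C4=C5); the mild phosphate base should leave the methyl ester and the aldol-type carbinol intact.

Step 10
Reactants: 16 furanose (Z)-5,5-diethoxy-2-methylpent-1-enyl compound
Product: 17 furanose (Z)-2-methyl-5-oxopent-1-enyl compound
Conditions: AcOH/THF/H2O (3:1:1), 35 °C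
Reagents that add atoms: water, O
Why: Mild acetal hydrolysis of the acyclic diethyl acetal should be much faster than that of the bicyclic 1,2-O-isopropylidene acetal, which stays in place.

Step 11
Reactants: 17 furanose (Z)-2-methyl-5-oxopent-1-enyl compound; 18 ethyltriphenylphosphonium iodide
Product: 22 furanose (1Z,5Z)-6-iodo-2-methylhepta-1,5-dienyl compound, via ethylidenetriphenylphosphorane 19 (not isolated), via (1-iodoethyl)triphenylphosphonium iodide 20 (not isolated), via (1-iodoethylidene)triphenylphosphorane 21 (not isolated)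
Conditions: n-BuLi, THF, rt; I2, −78 °C; NaN(SiMe3)2, −78 °C; then 17, −78 to −20 °C
Reagents that add atoms: iodine, II
Why: Wittig olefination with the α-iodo ylide (Stork–Zhao type) is expected to give the (Z)-2-iodoalkene with iodine cis to C2, the geometry needed for Z-C1=C10.

Step 12
Reactants: 22 furanose (1Z,5Z)-6-iodo-2-methylhepta-1,5-dienyl compound
Product: 24 seco-aldehyde (spiro γ-lactone/dioxolane), via 2,3-O-isopropylidene lactol 23 (not isolated)
Conditions: CSA (1.3 equiv), acetone, rt; then PhMe, 4 Å MS, 60 °C
Reagents that add atoms: none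
Why: Acid-catalysed acetal migration (ionisation at the anomeric oxygen and recapture by the cis tertiary O7–H) should give the preferred 2,3-O-isopropylidene lactol, whose open-chain tautomer undergoes transesterification (lactonisation) of the freed C6–OH with the methyl ester as methanol is removed; all stereocentres are retained, O8 is blocked, and the C9 aldehyde is released.

Step 13
Reactants: 24 seco-aldehyde (spiro γ-lactone/dioxolane)
Product: 25 ten-membered allylic alcohol (C9 epimers)
Conditions: CrCl2 (8 equiv), NiCl2 (2 mol %), DMSO/THF, rt, slow addition to 0.002 M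
Reagents that add atoms: none
Why: NiCl2 is reduced by CrCl2 to zerovalent nickel, which inserts into the C10–I bond, and transmetalation gives a trivalent alkenylchromium species that adds to the C9 aldehyde and forms the C9–C10 bond (Nozaki–Hiyama–Kishi reaction; its macrocyclic variant on alkenyl iodide/aldehyde pairs is the closest known reaction type for medium carbocycles). The ten-membered carbocycle is closed in a 10-exo-trig mode, the C9 oxygen staying outside the ring as the chromium alkoxide. The new C9 carbinol centre is at best biased by approach anti to the dioxolane O8 (Felkin-type), but its configuration is irrelevant because both epimers are oxidised to the same ketone in step 14. The step needs ring closure to win over intermolecular coupling: the cis-fused γ-lactone (O–C6–C7–C11–C12) holds the C5 and C8 arms on one face, the temporary dioxolane across O7/O8 fixes the C6–C7–C8–C9 torsion syn, the Z alkenes C4=C5 and C1=C10 fold the chain, and slow addition keeps the concentration low. Chemoselectivity rests on the organochromium reagent, which leaves the lactone, the tertiary amine and the acetal untouched, and the trisubstituted alkenyl–chromium bond keeps the Z geometry that the ring demands anyway.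

Step 14
Reactants: 25 ten-membered allylic alcohol (C9 epimers)
Product: 26 ten-membered enone (7,8-O-isopropylidene)
Conditions: Dess–Martin periodinane, CH2Cl2, 0 °C to rt
Reagents that add atoms: none
Why: Dess–Martin oxidation of the allylic alcohol should give the C9 enone and remove the uncontrolled C9 centre.

Step 15
Reactants: 26 ten-membered enone (7,8-O-isopropylidene)
Product: 27 7,8-dihydroxy enone
Conditions: TFA/H2O (9:1), 0 °C; NaHCO3 work-up
Reagents that add atoms: none
Why: Aqueous acid acetal cleavage removes the temporary dioxolane ring and frees the secondary C8–OH and the tertiary C7–OH without touching the lactone or the enone.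

Step 16
Reactants: 27 7,8-dihydroxy enone; 28 angelic acid
Product: 30 8-O-angelate (amine adduct), via angelic 2,4,6-trichlorobenzoic anhydride 29 (not isolated)
Conditions: 2,4,6-trichlorobenzoyl chloride, Et3N, PhMe, rt; then 27, 75 °C
Reagents that add atoms: none
Why: Yamaguchi-type acylation through the mixed anhydride, run without a nucleophilic catalyst, should esterify only the secondary C8–OH (the tertiary C7–OH is inert) and keep the Z geometry of the angeloyl group.

Step 17
Reactants: 30 8-O-angelate (amine adduct)
Product: 31 trimethylammonium iodide of 30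
Conditions: MeI (excess), MeCN, rt
Reagents that add atoms: iodomethane, CI
Why: Quaternisation (Menshutkin reaction) of the tertiary amine, the only nucleophilic site, turns it into a leaving group.

Step 18
Reactants: 31 trimethylammonium iodide of 30
Product: 32 target CNP0276177.1
Conditions: aq. NaHCO3, EtOAc, rt
Reagents that add atoms: none
Why: Mild base should trigger E1cB (Hofmann-type) elimination of trimethylamine from the β-ammonio lactone, unveiling the α-methylene group and erasing the C11 centre.

## Compound list

1 | L-arabinose (drawn as the open-chain aldehyde) | O=C[C@H](O)[C@@H](O)[C@@H](O)CO | starting material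
2 | 5-O-(tert-butyldiphenylsilyl)-L-arabinofuranose (anomer mixture) | OC1O[C@@H](CO[Si](c2ccccc2)(c2ccccc2)C(C)(C)C)[C@H](O)[C@H]1O | intermediate
3 | 5-O-TBDPS-1,2-O-isopropylidene-β-L-arabinofuranose (3-OH free, trans to O2) | CC1(C)O[C@H]2[C@@H](O1)O[C@@H](CO[Si](c1ccccc1)(c1ccccc1)C(C)(C)C)[C@@H]2O | intermediate
4 | 5-O-TBDPS-1,2-O-isopropylidene-β-L-threo-pentofuranos-3-ulose | CC1(C)O[C@H]2[C@@H](O1)O[C@@H](CO[Si](c1ccccc1)(c1ccccc1)C(C)(C)C)C2=O | intermediate
5 | methyl 3-(dimethylamino)propanoate | CN(C)CCC(=O)OC | starting material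
6 | lithium enolate of 5 (formed in the flask) | CN(C)CC=C(OC)O[Li] | intermediate
7 | 3-C-[2-(dimethylamino)-1-(methoxycarbonyl)ethyl]-5-O-TBDPS-1,2-O-isopropylidene-β-L-lyxofuranose (tertiary OH cis to O2; side-chain CH epimers) | CC1(C)O[C@H]2[C@@H](O1)O[C@@H](CO[Si](c1ccccc1)(c1ccccc1)C(C)(C)C)[C@]2(O)C(CN(C)C)C(=O)OC | intermediate
8 | 3-C-[2-(dimethylamino)-1-(methoxycarbonyl)ethyl]-1,2-O-isopropylidene-β-L-lyxofuranose | CC1(C)O[C@H]2[C@@H](O1)O[C@@H](CO)[C@]2(O)C(CN(C)C)C(=O)OC | intermediate
9 | 3-C-[2-(dimethylamino)-1-(methoxycarbonyl)ethyl]-1,2-O-isopropylidene-β-L-lyxo-pentodialdo-1,4-furanose (C5 aldehyde) | CC1(C)O[C@H]2[C@@H](O1)O[C@@H](C=O)[C@]2(O)C(CN(C)C)C(=O)OC | intermediate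
10 | triphenylphosphine | c1ccc(cc1)P(c1ccccc1)c1ccccc1 | starting material
11 | (dibromomethylene)triphenylphosphorane (formed in the flask) | BrC(Br)=P(c1ccccc1)(c1ccccc1)c1ccccc1 | intermediate
12 | furanose of 9 in which C4 carries a 2,2-dibromovinyl group | CC1(C)O[C@H]2[C@@H](O1)O[C@@H](C=C(Br)Br)[C@]2(O)C(CN(C)C)C(=O)OC | intermediate
13 | furanose in which C4 carries a (Z)-2-bromoprop-1-enyl group (bromine cis to the ring carbon) | CC1(C)O[C@H]2[C@@H](O1)O[C@@H](/C=C(/C)Br)[C@]2(O)C(CN(C)C)C(=O)OC | intermediate
14 | acrolein diethyl acetal (3,3-diethoxyprop-1-ene) | C=CC(OCC)OCC | starting material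
15 | B-(3,3-diethoxypropyl)-9-borabicyclo[3.3.1]nonane (formed in the flask) | CCOC(CCB1C2CCCC1CCC2)OCC | intermediate
16 | furanose in which C4 carries a (Z)-5,5-diethoxy-2-methylpent-1-enyl group | CC1(C)O[C@H]2[C@@H](O1)O[C@@H](/C=C(/C)CCC(OCC)OCC)[C@]2(O)C(CN(C)C)C(=O)OC | intermediate
17 | furanose in which C4 carries a (Z)-2-methyl-5-oxopent-1-enyl group | CC1(C)O[C@H]2[C@@H](O1)O[C@@H](/C=C(/C)CCC=O)[C@]2(O)C(CN(C)C)C(=O)OC | intermediate
18 | ethyltriphenylphosphonium iodide | CC[P+](c1ccccc1)(c1ccccc1)c1ccccc1.[I-] | starting material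
19 | ethylidenetriphenylphosphorane (formed in the flask) | CC=P(c1ccccc1)(c1ccccc1)c1ccccc1 | intermediate
20 | (1-iodoethyl)triphenylphosphonium iodide (formed in the flask) | CC(I)[P+](c1ccccc1)(c1ccccc1)c1ccccc1.[I-] | intermediate
21 | (1-iodoethylidene)triphenylphosphorane (formed in the flask) | CC(I)=P(c1ccccc1)(c1ccccc1)c1ccccc1 | intermediate
22 | furanose in which C4 carries a (1Z,5Z)-6-iodo-2-methylhepta-1,5-dienyl group (1,2-O-isopropylidene, tertiary 3-OH, 3-C-CH(CH2NMe2)CO2Me) | CC1(C)O[C@H]2[C@@H](O1)O[C@@H](/C=C(/C)CC/C=C(/C)I)[C@]2(O)C(CN(C)C)C(=O)OC | intermediate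
23 | 2,3-O-isopropylidene lactol isomer of 22 (free anomeric OH; formed in the flask) | OC1O[C@@H](/C=C(/C)CC/C=C(/C)I)[C@]2(OC(C)(C)O[C@@H]12)C(CN(C)C)C(=O)OC | intermediate
24 | seco-aldehyde: γ-lactone (O–C6–C7–C11–C12, C11 bearing CH2NMe2) spiro-fused at C7 to the O7/O8 2,2-dimethyl-1,3-dioxolane; C8 bears the C9 aldehyde, C6 the (1Z,5Z)-6-iodo-2-methylhepta-1,5-dienyl chain | CN(C)CC1C(=O)O[C@@H](/C=C(/C)CC/C=C(/C)I)[C@]12OC(C)(C)O[C@H]2C=O | intermediate
25 | 13-(dimethylamino)-9-hydroxy-7,8-(isopropylidenedioxy)germacra-1(10)Z,4Z-dien-12,6-olide (C9 and C11 epimers; H6 and O7 cis, O7 and O8 cis) | CN(C)CC1C(=O)O[C@H]2/C=C(/C)CC/C=C(/C)C(O)[C@@H]3OC(C)(C)O[C@]123 | intermediate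
26 | 13-(dimethylamino)-7,8-(isopropylidenedioxy)-9-oxogermacra-1(10)Z,4Z-dien-12,6-olide | CN(C)CC1C(=O)O[C@H]2/C=C(/C)CC/C=C(/C)C(=O)[C@@H]3OC(C)(C)O[C@]123 | intermediate
27 | 13-(dimethylamino)-7,8-dihydroxy-9-oxogermacra-1(10)Z,4Z-dien-12,6-olide | CN(C)CC1C(=O)O[C@H]2/C=C(/C)CC/C=C(/C)C(=O)[C@H](O)[C@@]12O | intermediate
28 | angelic acid ((Z)-2-methylbut-2-enoic acid) | C/C=C(/C)C(=O)O | starting material
29 | angelic 2,4,6-trichlorobenzoic anhydride (formed in the flask) | C/C=C(/C)C(=O)OC(=O)c1c(Cl)cc(Cl)cc1Cl | intermediate
30 | 8-angeloyloxy-13-(dimethylamino)-7-hydroxy-9-oxogermacra-1(10)Z,4Z-dien-12,6-olide | CN(C)CC1C(=O)O[C@H]2/C=C(/C)CC/C=C(/C)C(=O)[C@H](OC(=O)/C(C)=C\C)[C@@]12O | intermediate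
31 | trimethylammonium iodide of 30 | C[N+](C)(C)CC1C(=O)O[C@H]2/C=C(/C)CC/C=C(/C)C(=O)[C@H](OC(=O)/C(C)=C\C)[C@@]12O.[I-] | intermediate
32 | (6S,7R,8R)-8-angeloyloxy-7-hydroxy-9-oxogermacra-1(10)Z,4Z,11(13)-trien-12,6-olide (CNP0276177.1) | C=C1C(=O)O[C@H]2/C=C(/C)CC/C=C(/C)C(=O)[C@H](OC(=O)/C(C)=C\C)[C@@]12O | target

Total steps: 18
Longest linear sequence: 18 steps (from L-arabinose 1 to 32)

## Steps most likely to fail, with fallbacks

1. Step 13 (ring closure). Intermolecular coupling to oligomers, or protonation of the alkenylchromium before it reaches the aldehyde, may outrun closure of the medium ring. The fallback closes the same bond at the ketone oxidation level by an acylative Stille macrocyclisation. Setting out from 24, hexamethylditin and Pd(PPh3)4 would convert the alkenyl iodide into the trimethylstannyl aldehyde F1. Pinnick oxidation (NaClO2, NaH2PO4, 2-methyl-2-butene) would give the stannyl carboxylic acid F2, and 1-chloro-N,N,2-trimethylprop-1-en-1-amine would give the stannyl acid chloride F3. Intramolecular Stille acylation (Pd2(dba)3, tri(2-furyl)phosphine, high dilution) would then deliver enone 26 directly, where the route is rejoined and step 14 is no longer needed.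

2. Step 12 (acetal migration and lactol-to-lactone transposition). The sequence may stall at the lactol because ring–chain tautomerism and transesterification are slow, or acid may ionise the allylic C6–O bond. The fallback is a reductive detour that removes the lactol equilibrium. Setting out from 22, the acetal migration alone (CSA, acetone, rt) would be stopped at lactol 23, which is isolated and reduced with NaBH4 to the open-chain diol F4. Acid-catalysed lactonisation of its secondary C6–OH (CSA, PhMe, 60 °C; five-membered lactone preferred over the six-membered one through the primary alcohol) would give the hydroxymethyl lactone F5. Dess–Martin oxidation of the primary alcohol returns to 24.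

3. Step 16 (angeloylation). Z-to-E isomerisation of the angeloyl unit to the tiglate, or base-induced epimerisation at C8 during slow acylation of a hindered alcohol, may erode the product. The fallback builds the angelate on the substrate instead of transferring it. Setting out from 27, DCC/DMAP esterification of the C8–OH with 2-(diphenoxyphosphoryl)propanoic acid would give the phosphonate ester F6. Z-selective Horner–Wadsworth–Emmons olefination with acetaldehyde (NaI, DBU, THF, 0 °C) would form the (Z)-2-methylbut-2-enoate in place and return to 30.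

Further compounds
F1 | step 13 | trimethylstannyl aldehyde (24 with SnMe3 in place of iodine, Z retained) | CN(C)CC1C(=O)O[C@@H](/C=C(/C)CC/C=C(/C)[Sn](C)(C)C)[C@]12OC(C)(C)O[C@H]2C=O
F2 | step 13 | stannyl carboxylic acid (C9 acid) | CN(C)CC1C(=O)O[C@@H](/C=C(/C)CC/C=C(/C)[Sn](C)(C)C)[C@]12OC(C)(C)O[C@H]2C(=O)O
F3 | step 13 | stannyl acid chloride (C9 acyl chloride) | CN(C)CC1C(=O)O[C@@H](/C=C(/C)CC/C=C(/C)[Sn](C)(C)C)[C@]12OC(C)(C)O[C@H]2C(=O)Cl
F4 | step 12 | open-chain diol (C9 primary alcohol, free C6–OH, O7/O8 dioxolane, methyl ester) | OC[C@@H]1OC(C)(C)O[C@@]1([C@@H](O)/C=C(/C)CC/C=C(/C)I)C(CN(C)C)C(=O)OC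
F5 | step 12 | hydroxymethyl lactone (24 with CH2OH at C9) | CN(C)CC1C(=O)O[C@@H](/C=C(/C)CC/C=C(/C)I)[C@]12OC(C)(C)O[C@H]2CO
F6 | step 16 | 8-O-[2-(diphenoxyphosphoryl)propanoyl] ester of 27 | CN(C)CC1C(=O)O[C@H]2/C=C(/C)CC/C=C(/C)C(=O)[C@H](OC(=O)C(C)P(=O)(Oc3ccccc3)Oc3ccccc3)[C@@]12O
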